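## Retrosynthetic overview

1. Target 25 is the p-coumarate (on the C1 oxygen) of a 1β-hydroxydrim-7-ene-11,12-dial. The endgame is phenol desilylation ⇐ double Swern oxidation of the 11,12-diol ⇐ acylation of C1–OH ⇐ triol 16 ⇐ LiAlH4 reduction of the conjugated 12,11-lactone 15.
2. Lactone 15 ⇐ aldehyde reduction, lactonisation and olefin shift on the 6-ene octalin 12. Both carbocycles of 12 are made at once from the acyclic trienal 11 by an intramolecular Diels–Alder reaction that forms C5–C10 and C8–C9; no ring exists before it.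
3. Enabling feature: ring B (C5–C6–C7–C8–C9–C10) is a cyclohexene in disguise, because the C7=C8 enal is the conjugation isomer of a C6=C7 olefin. C5=C6–C7=C8 is then a diene and C9=C10 (formyl on C9, methyl on quaternary C10) an (E)-enal dienophile. The ring-fusion bond C5–C10 belongs to rings A and B, so the chain C1–C2–C3–C4 of ring A (gem-dimethyl C4, oxygenated C1) is the tether. The cis 1,4-dicarbonyl pair gives the activation (C11) and the handle for the olefin shift (C12).
4. Trienal 11 ⇐ carbinol 8, whose C1 stereocentre (the only one not made in the cycloaddition) is set by ligand-controlled addition of a dialkylzinc to enal 5 ⇐ trienoate 4 ⇐ ester 1 and phosphonate 2.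

Key step: step 6

Remark: drimane numbering is used for the bicyclic compounds (C4 gem-dimethyl, C10 angular methyl, C11 on C9, C12 on C8; β is the face of the C10 methyl group). The absolute sense of the zinc addition in step 2 is assigned by analogy and would be checked on 8 (Mosher esters) before going on.

## Route

Step 1
Reactants: 1 methyl 2,2-dimethylbut-3-enoate; 2 triethyl 4-phosphonocrotonate
Product: 4 ethyl (2E,4E)-6,6-dimethylocta-2,4,7-trienoate, via 2,2-dimethylbut-3-enal 3 (not isolated)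
Conditions: iBu2AlH (1.05 equiv), CH2Cl2, −78 °C; then 2/LiN(SiMe3)2, THF, −78 °C → rt
Reagents that add atoms: none
Why: One-pot ester half-reduction and vinylogous Horner–Wadsworth–Emmons olefination; the α-quaternary ester stops at the aluminium hemiacetal, the released aldehyde cannot enolise, and the stabilised phosphonate anion should give the (E)-olefin while the crotonate geometry is kept.

Step 2
Reactants: 4 ethyl (2E,4E)-6,6-dimethylocta-2,4,7-trienoate; 5 (E)-4-acetoxy-2-methylbut-2-enal
Product: 8 ethyl (2E,4E,9R,10E)-12-acetoxy-9-hydroxy-6,6,10-trimethyldodeca-2,4,10-trienoate, via alkyldiethylborane 6 (not isolated), via dialkylzinc 7 (not isolated)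
Conditions: 4 (2.4 equiv), Et2BH (from BH3·SMe2 + 2 Et3B), Et2O, 0 °C → rt; Et2Zn (neat), 0 °C, volatiles off in vacuo; 5 (1 equiv), Ti(OiPr)4, (1S,2S)-1,2-bis(trifluoromethanesulfonamido)cyclohexane (8 mol %), toluene, −20 °C; aq. NH4Cl
Reagents that add atoms: none
Why: Hydroboration of the terminal vinyl group (the dienoate is electron-poor and flanked by the quaternary carbon), boron–zinc exchange, and titanium/bis-sulfonamide-catalysed enantioselective 1,2-addition of the functionalised dialkylzinc to an α-methyl enal (Knochel-type addition). The ligand selects the aldehyde face: the (1S,2S) ligand is specified as the antipode of the one that gives (S)-carbinols in this priority pattern, so the (R)-carbinol is expected. Only one alkyl group of 7 transfers, hence the excess of the cheap fragment 4.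

Step 3
Reactants: 8 ethyl (2E,4E,9R,10E)-12-acetoxy-9-hydroxy-6,6,10-trimethyldodeca-2,4,10-trienoate
Product: 9 ethyl (2E,4E,9R,10E)-12-acetoxy-6,6,10-trimethyl-9-(pivaloyloxy)dodeca-2,4,10-trienoate
Conditions: PivCl, pyridine, DMAP (cat.), CH2Cl2, 0 °C → rt
Reagents that add atoms: pivaloyl chloride, CC(C)(C)C(=O)Cl
Why: DMAP-catalysed O-acylation of the secondary allylic alcohol; no bond at the stereocentre is broken, and the pivalate survives the next ethanolysis but falls to LiAlH4 in step 8.

Step 4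
Reactants: 9 ethyl (2E,4E,9R,10E)-12-acetoxy-6,6,10-trimethyl-9-(pivaloyloxy)dodeca-2,4,10-trienoate
Product: 10 ethyl (2E,4E,9R,10E)-12-hydroxy-6,6,10-trimethyl-9-(pivaloyloxy)dodeca-2,4,10-trienoate
Conditions: K2CO3 (0.3 equiv), EtOH, 0 °C → rt
Reagents that add atoms: none
Why: Base-catalysed transesterification removes the unhindered primary acetate much faster than the pivalate; ethanol as solvent leaves the ethyl ester unchanged.

Step 5
Reactants: 10 ethyl (2E,4E,9R,10E)-12-hydroxy-6,6,10-trimethyl-9-(pivaloyloxy)dodeca-2,4,10-trienoate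
Product: 11 ethyl (2E,4E,9R,10E)-6,6,10-trimethyl-12-oxo-9-(pivaloyloxy)dodeca-2,4,10-trienoate
Conditions: MnO2 (activated, excess), CH2Cl2, rt
Reagents that add atoms: none
Why: Heterogeneous oxidation of the primary allylic alcohol to the enal under neutral conditions, which should keep the (E)-geometry and the γ-stereocentre.

Step 6
Reactants: 11 ethyl (2E,4E,9R,10E)-6,6,10-trimethyl-12-oxo-9-(pivaloyloxy)dodeca-2,4,10-trienoate
Product: 12 ethyl 11-oxo-1β-pivaloyloxydrim-6-en-12-oate (trans-decalin; 5α-H; 8α-H; 9α-H; C10 methyl β)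
Conditions: toluene (0.01 M), BHT (cat.), 150 °C, sealed tube
Reagents that add atoms: none
Why: Thermal, concerted but asynchronous intramolecular [4+2] cycloaddition of a 1,7,9-decatriene (type 1 IMDA): the (E,E)-diene C5=C6–C7=C8 adds suprafacially across the (E)-enal C9=C10, the remote diene terminus C5 bonding to the enal β-carbon C10 and the ester-bearing C8 to the formyl-bearing C9, which is also the electronically preferred "ortho" pairing; the closest known reaction type is the endo-selective IMDA of acyclic trienes with terminally activated (E)-dienophiles, including tethers with a 4,4-dimethyl group and a C1 oxygen used for 1-oxygenated drimanes. Ring B closes as the six-membered cycloaddition ring through both new bonds, and ring A closes through the C5–C10 bond alone over the four-carbon C1–C4 tether in a chair-like, fused (anti) mode. C9 and C10 are fixed relative to each other by the (E)-enal geometry (formyl cis to methyl), C8 by the (E,E)-diene geometry, and the trans ring fusion C5/C10 by the transition state in which formyl and methyl are endo and the tether exo. The absolute sense comes from C1: in the chair-like tether the pivalate lies equatorial and anti to the forming C5–C10 bond with C1–H inside against C9–H, so the diene should add to the face that gives the 1β-oxygen/10β-methyl relationship. The step needs trans over cis fusion and one π-face; the endo preference of the formyl group, the equatorial pivalate and the gem-dimethyl group at C4 (reactive-rotamer effect, and no 1,5-hydrogen shift is possible in this diene) are meant to secure this, and dilution suppresses intermolecular cycloaddition.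

Step 7
Reactants: 12 ethyl 11-oxo-1β-pivaloyloxydrim-6-en-12-oate
Product: 15 1β-pivaloyloxydrim-7-en-12,11-olide (1β-pivaloyloxycinnamolide), via hydroxy ester 13 (not isolated), via 6-ene lactone 14 (not isolated)
Conditions: NaBH4, EtOH, 0 °C; AcOH quench, solvent exchange; DBU, toluene, 60 °C
Reagents that add atoms: none
Why: Chemoselective aldehyde reduction; the new C11 carbinol is cis to the C8 ester and should close the γ-lactone, and DBU then moves the olefin into conjugation through the dienolate (deprotonation at C8, protonation at C6). The C8 centre is erased, and C9 cannot epimerise because it is no longer α to a carbonyl group.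

Step 8
Reactants: 15 1β-pivaloyloxydrim-7-en-12,11-olide
Product: 16 drim-7-ene-1β,11,12-triol
Conditions: LiAlH4 (excess), THF, 0 °C → rt; aq. KNaC4H4O6 work-up
Reagents that add atoms: none
Why: 1,2-Reduction of the α-alkylidene lactone to the allylic 11,12-diol (the cinnamolide-to-diol reduction) with reductive cleavage of the pivalate in the same operation; no stereocentre is touched.

Step 9
Reactants: 16 drim-7-ene-1β,11,12-triol
Product: 17 11,12-bis(triethylsilyloxy)drim-7-en-1β-ol
Conditions: Et3SiCl (2.1 equiv), imidazole, CH2Cl2, −20 → 0 °C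
Reagents that add atoms: chlorotriethylsilane, CC[Si](CC)(CC)Cl
Why: Selective silylation; the two primary hydroxyl groups should react far faster than the secondary C1 hydroxyl next to the quaternary C10.

Step 10
Reactants: 18 (E)-p-coumaric acid
Product: 20 (E)-3-[4-(tert-butyldimethylsilyloxy)phenyl]prop-2-enoic acid, via bis-silylated coumarate 19 (not isolated)
Conditions: tBuMe2SiCl (2.3 equiv), imidazole, DMF, rt; then AcOH/THF/H2O, rt
Reagents that add atoms: tert-butyl(chloro)dimethylsilane, CC(C)(C)[Si](C)(C)Cl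
Why: Bis-silylation followed by selective hydrolysis of the labile silyl ester; the aryl silyl ether is stable to dilute acetic acid and the (E)-olefin is untouched.

Step 11
Reactants: 17 11,12-bis(triethylsilyloxy)drim-7-en-1β-ol; 20 (E)-3-[4-(tert-butyldimethylsilyloxy)phenyl]prop-2-enoic acid
Product: 22 11,12-bis(triethylsilyloxy)drim-7-en-1β-yl (E)-3-[4-(tert-butyldimethylsilyloxy)phenyl]prop-2-enoate, via mixed anhydride 21 (not isolated)
Conditions: 20, 2,4,6-trichlorobenzoyl chloride, Et3N, THF, rt; then 17, DMAP, toluene, 60 °C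
Reagents that add atoms: none
Why: Yamaguchi esterification; the acylpyridinium formed from the mixed anhydride is electrophilic enough for the hindered equatorial C1 hydroxyl, and acylation at oxygen leaves the C1 configuration and the (E)-cinnamate geometry unchanged.

Step 12
Reactants: 22 11,12-bis(triethylsilyloxy)drim-7-en-1β-yl (E)-3-[4-(tert-butyldimethylsilyloxy)phenyl]prop-2-enoate
Product: 23 11,12-dihydroxydrim-7-en-1β-yl (E)-3-[4-(tert-butyldimethylsilyloxy)phenyl]prop-2-enoate
Conditions: PPTS, MeOH/CH2Cl2, 0 °C → rt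
Reagents that add atoms: none
Why: Mild acid methanolysis of the two primary triethylsilyl ethers; the aryl tert-butyldimethylsilyl ether and the ester are stable to pyridinium tosylate.

Step 13
Reactants: 23 11,12-dihydroxydrim-7-en-1β-yl (E)-3-[4-(tert-butyldimethylsilyloxy)phenyl]prop-2-enoate
Product: 24 11,12-dioxodrim-7-en-1β-yl (E)-3-[4-(tert-butyldimethylsilyloxy)phenyl]prop-2-enoate
Conditions: (COCl)2, DMSO, CH2Cl2, −78 °C; Et3N, −78 → −30 °C; cold pH 7 buffer
Reagents that add atoms: none
Why: Double Swern oxidation (the drim-7-ene-11,12-diol to polygodial precedent); both carbinols become alkoxysulfonium salts before base is added, so no lactol can form, and cold, brief exposure to Et3N should leave the base-sensitive C9 centre as set.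

Step 14
Reactants: 24 11,12-dioxodrim-7-en-1β-yl (E)-3-[4-(tert-butyldimethylsilyloxy)phenyl]prop-2-enoate
Product: 25 1β-[(E)-4-hydroxycinnamoyloxy]drim-7-ene-11,12-dial (1R,5S,9R,10S; CNP0187624.1)
Conditions: Bu4NF (1.1 equiv), AcOH (1.3 equiv), THF, 0 °C
Reagents that add atoms: none
Why: Fluoride cleaves the aryl silyl ether selectively; the acetic acid buffer keeps the medium non-basic so that C9, the ene-dial and the ester should survive.

## Compound list

1 | methyl 2,2-dimethylbut-3-enoate | C=CC(C)(C)C(=O)OC | starting material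
2 | triethyl 4-phosphonocrotonate, ethyl (E)-4-(diethoxyphosphoryl)but-2-enoate | CCOC(=O)/C=C/CP(=O)(OCC)OCC | starting material
3 | 2,2-dimethylbut-3-enal | C=CC(C)(C)C=O | intermediate
4 | ethyl (2E,4E)-6,6-dimethylocta-2,4,7-trienoate | C=CC(C)(C)/C=C/C=C/C(=O)OCC | intermediate
5 | (E)-4-acetoxy-2-methylbut-2-enal | CC(=O)OC/C=C(\C)C=O | starting material
6 | ethyl (2E,4E)-8-(diethylboranyl)-6,6-dimethylocta-2,4-dienoate | CCB(CC)CCC(C)(C)/C=C/C=C/C(=O)OCC | intermediate
7 | bis[(4E,6E)-8-ethoxy-3,3-dimethyl-8-oxoocta-4,6-dien-1-yl]zinc | CCOC(=O)/C=C/C=C/C(C)(C)CC[Zn]CCC(C)(C)/C=C/C=C/C(=O)OCC | intermediate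
8 | ethyl (2E,4E,9R,10E)-12-acetoxy-9-hydroxy-6,6,10-trimethyldodeca-2,4,10-trienoate | CCOC(=O)/C=C/C=C/C(C)(C)CC[C@@H](O)/C(C)=C/COC(C)=O | intermediate
9 | ethyl (2E,4E,9R,10E)-12-acetoxy-6,6,10-trimethyl-9-(pivaloyloxy)dodeca-2,4,10-trienoate | CCOC(=O)/C=C/C=C/C(C)(C)CC[C@@H](OC(=O)C(C)(C)C)/C(C)=C/COC(C)=O | intermediate
10 | ethyl (2E,4E,9R,10E)-12-hydroxy-6,6,10-trimethyl-9-(pivaloyloxy)dodeca-2,4,10-trienoate | CCOC(=O)/C=C/C=C/C(C)(C)CC[C@@H](OC(=O)C(C)(C)C)/C(C)=C/CO | intermediate
11 | ethyl (2E,4E,9R,10E)-6,6,10-trimethyl-12-oxo-9-(pivaloyloxy)dodeca-2,4,10-trienoate | CCOC(=O)/C=C/C=C/C(C)(C)CC[C@@H](OC(=O)C(C)(C)C)/C(C)=C/C=O | intermediate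
12 | ethyl 11-oxo-1β-pivaloyloxydrim-6-en-12-oate (5α-H, 8α-H, 9α-H, 10β-methyl) | CC1(C)CC[C@@H](OC(=O)C(C)(C)C)[C@]2(C)[C@@H](C=O)[C@@H](C(=O)OCC)C=C[C@@H]12 | intermediate
13 | ethyl 11-hydroxy-1β-pivaloyloxydrim-6-en-12-oate | CC1(C)CC[C@@H](OC(=O)C(C)(C)C)[C@]2(C)[C@@H](CO)[C@@H](C(=O)OCC)C=C[C@@H]12 | intermediate
14 | 1β-pivaloyloxydrim-6-en-12,11-olide (8α-H, cis-fused lactone) | CC1(C)CC[C@@H](OC(=O)C(C)(C)C)[C@]2(C)[C@H]3COC(=O)[C@H]3C=C[C@@H]12 | intermediate
15 | 1β-pivaloyloxydrim-7-en-12,11-olide | CC1(C)CC[C@@H](OC(=O)C(C)(C)C)[C@]2(C)[C@H]3COC(=O)C3=CC[C@@H]12 | intermediate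
16 | drim-7-ene-1β,11,12-triol | CC1(C)CC[C@@H](O)[C@]2(C)[C@@H](CO)C(CO)=CC[C@@H]12 | intermediate
17 | 11,12-bis(triethylsilyloxy)drim-7-en-1β-ol | CC1(C)CC[C@@H](O)[C@]2(C)[C@@H](CO[Si](CC)(CC)CC)C(CO[Si](CC)(CC)CC)=CC[C@@H]12 | intermediate
18 | (E)-p-coumaric acid | OC(=O)/C=C/c1ccc(O)cc1 | starting material
19 | tert-butyldimethylsilyl (E)-3-[4-(tert-butyldimethylsilyloxy)phenyl]prop-2-enoate | CC(C)(C)[Si](C)(C)OC(=O)/C=C/c1ccc(O[Si](C)(C)C(C)(C)C)cc1 | intermediate
20 | (E)-3-[4-(tert-butyldimethylsilyloxy)phenyl]prop-2-enoic acid | OC(=O)/C=C/c1ccc(O[Si](C)(C)C(C)(C)C)cc1 | intermediate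
21 | (E)-3-[4-(tert-butyldimethylsilyloxy)phenyl]prop-2-enoic 2,4,6-trichlorobenzoic anhydride | CC(C)(C)[Si](C)(C)Oc1ccc(/C=C/C(=O)OC(=O)c2c(Cl)cc(Cl)cc2Cl)cc1 | intermediate
22 | 11,12-bis(triethylsilyloxy)drim-7-en-1β-yl (E)-3-[4-(tert-butyldimethylsilyloxy)phenyl]prop-2-enoate | CC1(C)CC[C@@H](OC(=O)/C=C/c3ccc(O[Si](C)(C)C(C)(C)C)cc3)[C@]2(C)[C@@H](CO[Si](CC)(CC)CC)C(CO[Si](CC)(CC)CC)=CC[C@@H]12 | intermediate
23 | 11,12-dihydroxydrim-7-en-1β-yl (E)-3-[4-(tert-butyldimethylsilyloxy)phenyl]prop-2-enoate | CC1(C)CC[C@@H](OC(=O)/C=C/c3ccc(O[Si](C)(C)C(C)(C)C)cc3)[C@]2(C)[C@@H](CO)C(CO)=CC[C@@H]12 | intermediate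
24 | 11,12-dioxodrim-7-en-1β-yl (E)-3-[4-(tert-butyldimethylsilyloxy)phenyl]prop-2-enoate | CC1(C)CC[C@@H](OC(=O)/C=C/c3ccc(O[Si](C)(C)C(C)(C)C)cc3)[C@]2(C)[C@@H](C=O)C(C=O)=CC[C@@H]12 | intermediate
25 | 1β-[(E)-4-hydroxycinnamoyloxy]drim-7-ene-11,12-dial (1R,5S,9R,10S) | CC1(C)CC[C@@H](OC(=O)/C=C/c2ccc(O)cc2)[C@]2(C)[C@@H](C=O)C(C=O)=CC[C@@H]12 | target

## Step count and risks

Total step count: 14. Longest linear sequence: 13 (steps 1–9 and 11–14); step 10 prepares the acid in a side branch.

**Step 6 (cycloaddition).** What may go wrong: cycloaddition through the tether-endo transition state (cis ring fusion), addition of the diene to the other face of the enal, or a rate so low for the ester-deactivated diene that the enal isomerises thermally first. The fallback makes the diene electron-neutral and uses Lewis acid activation; it sets out from 4 and comes back at 14.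

iBu2AlH reduction of 4 should give (2E,4E)-6,6-dimethylocta-2,4,7-trien-1-ol F1, and tBuMe2SiCl/imidazole its silyl ether F2. The operations of step 2 then lead through the alkyldiethylborane F3 and the dialkylzinc F4 to the (R)-carbinol F5. The operations of steps 3 to 5 give the pivalate F6, the primary alcohol F7 and the trienal F8. With Me2AlCl in CH2Cl2 at −78 to −20 °C, F8 should cyclise through the formyl-endo transition state to the octalin F9. NaBH4 gives the C11 carbinol F10 and Bu4NF the 11,12-diol F11. TEMPO/PhI(OAc)2 should oxidise the less hindered C12 carbinol first and close the lactone 14, which DBU converts to 15 as in step 7.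

**Step 2 (zinc addition).** What may go wrong: competing hydroboration of the dienoate, incomplete boron–zinc exchange, or insufficient face discrimination in the addition. The fallback sets out from 4 and comes back at 8.

9-BBN then NaBO3·4H2O should give ethyl (2E,4E)-8-hydroxy-6,6-dimethylocta-2,4-dienoate F12, and I2/PPh3/imidazole the iodide F13. A Takai alkylchromium addition of F13 to 5 (CrCl2, catalytic cobalt phthalocyanine Co(C32H16N8), DMF) gives the racemic carbinol F14. MnO2 oxidises it to the enone F15, and Corey–Bakshi–Shibata reduction with the (S)-methyl oxazaborolidine and catecholborane at −78 °C (alkenyl as the large group) should return the (R)-carbinol 8.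

**Step 11 (esterification).** What may go wrong: slow acylation of the hindered C1 hydroxyl, so that the mixed anhydride is consumed by side reactions or silyl groups migrate on prolonged heating. The fallback sets out from 17 and comes back at 22.

Acylation of 17 with diethylphosphonoacetic acid (DCC, catalytic DMAP; a small acyl donor that reacts through the phosphonoketene) gives 11,12-bis(triethylsilyloxy)drim-7-en-1β-yl 2-(diethoxyphosphoryl)acetate F16. Horner–Wadsworth–Emmons olefination with commercial 4-(tert-butyldimethylsilyloxy)benzaldehyde under LiCl/iPr2NEt in MeCN should then build the (E)-cinnamate 22.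

## Further compounds

F1 | step 6 | (2E,4E)-6,6-dimethylocta-2,4,7-trien-1-ol | C=CC(C)(C)/C=C/C=C/CO
F2 | step 6 | tert-butyl{[(2E,4E)-6,6-dimethylocta-2,4,7-trien-1-yl]oxy}dimethylsilane | C=CC(C)(C)/C=C/C=C/CO[Si](C)(C)C(C)(C)C
F3 | step 6 | tert-butyl{[(2E,4E)-8-(diethylboranyl)-6,6-dimethylocta-2,4-dien-1-yl]oxy}dimethylsilane | CCB(CC)CCC(C)(C)/C=C/C=C/CO[Si](C)(C)C(C)(C)C
F4 | step 6 | bis[(4E,6E)-8-(tert-butyldimethylsilyloxy)-3,3-dimethylocta-4,6-dien-1-yl]zinc | CC(C)(C)[Si](C)(C)OC/C=C/C=C/C(C)(C)CC[Zn]CCC(C)(C)/C=C/C=C/CO[Si](C)(C)C(C)(C)C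
F5 | step 6 | (2E,4R,8E,10E)-12-(tert-butyldimethylsilyloxy)-4-hydroxy-3,7,7-trimethyldodeca-2,8,10-trien-1-yl acetate | CC(C)(C)[Si](C)(C)OC/C=C/C=C/C(C)(C)CC[C@@H](O)/C(C)=C/COC(C)=O
F6 | step 6 | (2E,4R,8E,10E)-1-acetoxy-12-(tert-butyldimethylsilyloxy)-3,7,7-trimethyldodeca-2,8,10-trien-4-yl pivalate | CC(C)(C)[Si](C)(C)OC/C=C/C=C/C(C)(C)CC[C@@H](OC(=O)C(C)(C)C)/C(C)=C/COC(C)=O
F7 | step 6 | (2E,4R,8E,10E)-12-(tert-butyldimethylsilyloxy)-1-hydroxy-3,7,7-trimethyldodeca-2,8,10-trien-4-yl pivalate | CC(C)(C)[Si](C)(C)OC/C=C/C=C/C(C)(C)CC[C@@H](OC(=O)C(C)(C)C)/C(C)=C/CO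
F8 | step 6 | (2E,4R,8E,10E)-12-(tert-butyldimethylsilyloxy)-3,7,7-trimethyl-1-oxododeca-2,8,10-trien-4-yl pivalate | CC(C)(C)[Si](C)(C)OC/C=C/C=C/C(C)(C)CC[C@@H](OC(=O)C(C)(C)C)/C(C)=C/C=O
F9 | step 6 | 12-(tert-butyldimethylsilyloxy)-11-oxodrim-6-en-1β-yl pivalate (5α-H, 8α-H, 9α-H) | CC1(C)CC[C@@H](OC(=O)C(C)(C)C)[C@]2(C)[C@@H](C=O)[C@@H](CO[Si](C)(C)C(C)(C)C)C=C[C@@H]12
F10 | step 6 | 12-(tert-butyldimethylsilyloxy)-11-hydroxydrim-6-en-1β-yl pivalate | CC1(C)CC[C@@H](OC(=O)C(C)(C)C)[C@]2(C)[C@@H](CO)[C@@H](CO[Si](C)(C)C(C)(C)C)C=C[C@@H]12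
F11 | step 6 | 11,12-dihydroxydrim-6-en-1β-yl pivalate | CC1(C)CC[C@@H](OC(=O)C(C)(C)C)[C@]2(C)[C@@H](CO)[C@@H](CO)C=C[C@@H]12
F12 | step 2 | ethyl (2E,4E)-8-hydroxy-6,6-dimethylocta-2,4-dienoate | CCOC(=O)/C=C/C=C/C(C)(C)CCO
F13 | step 2 | ethyl (2E,4E)-8-iodo-6,6-dimethylocta-2,4-dienoate | CCOC(=O)/C=C/C=C/C(C)(C)CCI
F14 | step 2 | ethyl (2E,4E,10E)-12-acetoxy-9-hydroxy-6,6,10-trimethyldodeca-2,4,10-trienoate (racemic) | CCOC(=O)/C=C/C=C/C(C)(C)CCC(O)/C(C)=C/COC(C)=O
F15 | step 2 | ethyl (2E,4E,10E)-12-acetoxy-6,6,10-trimethyl-9-oxododeca-2,4,10-trienoate | CCOC(=O)/C=C/C=C/C(C)(C)CCC(=O)/C(C)=C/COC(C)=O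
F16 | step 11 | 11,12-bis(triethylsilyloxy)drim-7-en-1β-yl 2-(diethoxyphosphoryl)acetate | CC1(C)CC[C@@H](OC(=O)CP(=O)(OCC)OCC)[C@]2(C)[C@@H](CO[Si](CC)(CC)CC)C(CO[Si](CC)(CC)CC)=CC[C@@H]12
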